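## The problem

Flowerine is (2S)-5-hydroxy-7-methoxy-2-(4-methoxyphenyl)-8-(3-methylbut-2-en-1-yl)chroman-4-one: an acylphloroglucinol ring A fused along C4a–C8a to the dihydropyranone ring C, which carries the 4-methoxyphenyl ring B at C2. Building the bicycle is not the hard part. The hard part is ring A, where five of six carbons are substituted: the oxygens at C5, C7 and C8a must become a free phenol, a methyl ether and the ring ether, and the prenyl group must go to C8 and not to the electronically similar C6. C2 is the only stereocentre, so no resident group can direct it and its (S) configuration has to come from a chiral catalyst. It is also labile: the flavanone is a β-aryloxy ketone and opens by retro-oxa-Michael reaction to the achiral 2'-hydroxychalcone under base, and more slowly under acid with heat, so C2 should be fixed late and kept away from base afterwards. The prenyl group does not tolerate strong Brønsted or Lewis acids, which rules out acidic deprotections at the end, and the 5-hydroxyl is chelated to the C4 carbonyl and awkward to protect and to free. What opens the synthesis is the pattern of ring A: oxygen on the alternate carbons C5, C7 and C8a, and the acyl carbon C4 on C4a, continuing into C3, C2 and ring B. This is the pattern of a poly-β-carbonyl chain begun by a cinnamoyl unit, so ring A can be made by an intramolecular Claisen acylation that forms C4a–C8a instead of by substitution on a ready-made arene.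

## Retrosynthesis

**C8–prenyl bond (18 ⇒ 15).** The last bond made is C8–CH2 of the prenyl group, formed from the 5-O-prenyl ether 15 by two consecutive [3,3] shifts through dienones 16 and 17. Friedel–Crafts prenylation of the phenol would not tell C6 from C8 and invites O-alkylation. A cross-coupling would first need a C8-selective halogenation beside a chelated phenol. Tethering the allyl unit to O5 makes the regiochemistry a matter of geometry: ortho carbon C4a is blocked, and ortho carbon C6 hands the group on to the para carbon C8. Precursor 15 has no C-prenyl group and no free phenol. The forward step needs a Lewis acid mild enough for the prenyl group and for C2.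

**Configuration at C2 (15 ⇒ 14).** The stereocentre is disconnected next, to racemic 14, by a catalytic kinetic resolution through asymmetric transfer hydrogenation. Closing chalcone 11 directly with a chiral base or hydrogen-bond catalyst was weighed as the way to set C2 in the ring-forming step. For unactivated 2'-hydroxychalcones such closures are known but give only partial enrichment, because the uncatalysed closure of a 2',6'-dihydroxychalcone competes and the product can reopen. The resolution costs one step and at most half of the material at this stage (the reduced enantiomer could be returned by reoxidation and base equilibration). In return it has direct precedent on flavanones and places the stereo-defining event after every step that could open ring C except the final rearrangement. Ether 14 is the best substrate for it because its ketone is no longer chelated by a peri hydroxyl.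

**O5–prenyl bond (14 ⇒ 12 + 13).** Cutting the ether bond gives racemic flavanone 12 and 3-methylbut-2-en-1-ol 13. Compound 12 has a single hydroxyl, so chemoselectivity is not an issue. The forward reaction must be neutral, since carbonate and a prenyl halide would open ring C; this points to a Mitsunobu etherification.

**O1–C2 bond (12 ⇒ 11).** Ring C is opened by retro-oxa-Michael reaction to chalcone 11. The two phenols of 11 are equivalent, so closure can give only one flavanone. A chalcone that already carried the prenyl group would close in two directions, which is why ring C is closed before prenylation. The forward step is a classical base-mediated isomerisation and is deliberately racemic.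

**C4a–C8a bond (11 ⇒ 9).** Ring A is cut between C4a and C8a (equivalent to C4a–C5 at the symmetric chalcone stage). This is a retro-Claisen acylation, giving the triketo ester chain 10, which is stored as the 4-methoxy-2-pyrone 9. Against a Friedel–Crafts acylation or a Claisen–Schmidt condensation on a purchased phloroglucinol derivative, this cut builds the arene with the 7-methoxy group and both ortho hydroxyls already in place from one isomerisation. Pyrone 9 has no carbocycle at all. The forward reaction must fold in the Claisen and not the aldol sense and must spare the enone.

**C4–C4a bond (9 ⇒ 3 + 6).** The side chain of 9 is cut between the pyrone methylene and the ketone carbonyl, giving the lithiated pyrone 7 (from 3) and Weinreb amide 6, joined through adduct 8. The amide is preferred to an ester or acid chloride because the tetrahedral adduct holds until work-up. The acidic product therefore cannot quench the nucleophile or react twice.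

**Starting materials (3 ⇒ 1 + 2; 6 ⇒ 4).** Pyrone 3 is the O-methyl ether of triacetic acid lactone 1, made with dimethyl sulfate 2. Amide 6 comes from (E)-4-methoxycinnamic acid 4 through acyl imidazole 5.

## Roads not taken

**Alternative 1:** Aryne annulation. The cut is double, O1–C8a and C4–C4a, separating ring A as an aryne from a three-carbon chain that already holds C2. Forward, CsF would release the C4a≡C8a aryne from silyl triflate A3. The alkoxide of methyl (S)-3-hydroxy-3-(4-methoxyphenyl)propanoate A2 would add at C8a, and the aryl anion at C4a would acylate on the ester to give the methoxymethyl-protected flavanone A1.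
- Merits: it is convergent, the C2–O bond is never broken, and A2 is available in high enantiomeric purity by asymmetric ketone hydrogenation. All material is carried forward, which is better than a resolution.
- Weak points: A3 is a benzene with six different substituents. Making it means solving the same C8-prenyl and oxygen-differentiation problem before the key step, in more steps than the whole adopted route. The C5 alkoxy group directs the alkoxide to C8a electronically, but C8a is shielded by the neighbouring prenyl group. The secondary alkoxide of a β-hydroxy ester is prone to retro-aldol cleavage and elimination. A1 still needs acidic removal of the acetal in the presence of the prenyl group and a labile C2.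
- Comparison: the adopted plan is weaker on stereochemical economy. It sets against this a ring A assembled from a cheap pyrone with no regiochemical question.

**Alternative 2:** Allylic etherification, then enol-silane metathesis. The cut is C3–C4 (as C3=C4), preceded by O1–C2. Forward, an iridium-catalysed branched-selective allylic etherification of a mono-silylated acylphloroglucinol would set C2. Silylation of the acetyl group would give diene A5, and the second-generation Grubbs catalyst would close ring C as the enol silane A4 with loss of ethylene.
- Merits: C2 is created catalytically without a resolution, and the ring closure is irreversible and cannot racemise. On stereocontrol this road is better than the adopted one.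
- Weak points: the nucleophile is a doubly ortho-substituted, chelated 2-hydroxyaryl ketone, a poor partner for the allyl-iridium intermediate. The branched aryl ether of an electron-rich cinnamyl system ionises easily and is itself an aryl allyl ether that can rearrange on heating. The metathesis must engage a 1,1-disubstituted enol silane flanked by two ortho substituents. The prenyl group cannot be present during metathesis, so after A4 come desilylation with basic fluoride (a risk to C2) and the same etherification and rearrangement as in the adopted route.
- Comparison: the road is longer and has three demanding steps. The adopted plan offers a shorter sequence of individually precedented reactions.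

**Alternative 3:** Carbene C–H insertion. The cut is C2–C3. Forward, a chiral dirhodium tetracarboxylate such as Rh2(PTTL)4, in the enantiomer that gives the (2S) product, would decompose diazo ketone A7, and the carbene at C3 would insert into the benzylic C–H of the 4-methoxybenzyl ether to give the 5-O-methyl flavanone A6.
- Merits: one step forms a C–C bond, ring C and the stereocentre, with the prenyl group and all oxygens in place and no chalcone equilibrium. In step count from A7 this is the shortest end game of all.
- Weak points: a carbene with a single acceptor group is the least selective class. The ether oxygen sits where it can capture the carbene as a five-membered oxonium ylide, and a [1,2]-shift of the stabilised benzyl group would then give a benzofuranone. Cyclopropanation of the prenyl alkene and addition to the electron-rich benzyl ring also compete. A6 needs a selective 5-O-demethylation with a reagent such as BCl3, which threatens both the prenyl group and C2. The arene of A7 again has to be built with full regiocontrol.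
- Comparison: the adopted plan is longer, but none of its steps depends on winning a chemoselectivity contest of this kind.

Key step: step 4

Remark: compounds 12 and 14 are racemates and are written without a descriptor at C2.

## Route

Step 1
Reactants: 1 4-hydroxy-6-methyl-2H-pyran-2-one; 2 dimethyl sulfate
Product: 3 4-methoxy-6-methyl-2H-pyran-2-one
Conditions: K2CO3, acetone, reflux
Reagents that add atoms: none
Why: Williamson-type O-methylation of a vinylogous carboxylic acid; with K2CO3 in acetone the 4-oxygen is alkylated and the 2-pyrone form is kept, the isomeric 2-methoxy-4-pyranone being at most a minor, separable by-product.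

Step 2
Reactants: 4 (E)-3-(4-methoxyphenyl)prop-2-enoic acid
Product: 6 (E)-N-methoxy-3-(4-methoxyphenyl)-N-methylprop-2-enamide, via acyl imidazole 5 (not isolated)
Conditions: 1,1'-carbonyldiimidazole, CH2Cl2, rt; then MeNHOMe·HCl, rt
Reagents that add atoms: N,O-dimethylhydroxylamine hydrochloride, CNOC.Cl
Why: Amide formation by acyl transfer through the acyl imidazole 5 (carbonyldiimidazole coupling); the mild activation leaves the E-alkene untouched.

Step 3
Reactants: 3 4-methoxy-6-methyl-2H-pyran-2-one; 6 (E)-N-methoxy-3-(4-methoxyphenyl)-N-methylprop-2-enamide
Product: 9 4-methoxy-6-[(E)-4-(4-methoxyphenyl)-2-oxobut-3-en-1-yl]-2H-pyran-2-one, via lithiated pyrone 7 (not isolated), via lithium hemiaminal adduct 8 (not isolated)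
Conditions: LiN(iPr)2 (2.1 equiv), 3 (2.0 equiv), THF, −78 °C; then 6 (1.0 equiv), −78 to −40 °C; AcOH, −78 °C
Reagents that add atoms: none
Why: Lithium diisopropylamide removes a proton from the 6-methyl group, which is vinylogous to the lactone carbonyl, and the dienolate 7 is C-acylated by the Weinreb amide (Weinreb ketone synthesis). The chelated adduct 8 holds until the acid quench, so the acidic keto pyrone 9 neither protonates 7 nor reacts twice; 1,2-addition is the normal course for lithium nucleophiles with unsaturated N-methoxy-N-methylamides, and the lithium of 7 and 8 is lost on quench.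

Step 4
Reactants: 9 4-methoxy-6-[(E)-4-(4-methoxyphenyl)-2-oxobut-3-en-1-yl]-2H-pyran-2-one
Product: 11 (E)-1-(2,6-dihydroxy-4-methoxyphenyl)-3-(4-methoxyphenyl)prop-2-en-1-one, via ring-opened enol ether keto ester 10 (not isolated)
Conditions: Mg(OMe)2 (6 equiv), MeOH, reflux, argon; then cold 1 M HCl
Reagents that add atoms: none
Why: Methoxide adds to the lactone carbonyl of 9 and the ring opens to the magnesium enolate of ester 10, in which the old pyrone C3=C4 bond survives as a methyl enol ether that keeps the ester and the chain on the same side. The methylene between the two ketones is the most acidic site; as its magnesium-chelated diketonate it attacks the ester carbonyl, methoxide leaves, and double enolisation of the resulting 2-acylcyclohexenedione gives the aromatic ring, so the step is overall an isomerisation. The closest known reaction type is the Mg(OMe)2-mediated Claisen recyclisation of 6-(2-oxoalkyl)-4-methoxy-2-pyrones and of 3,5,7-triketo esters to acylphloroglucinols, that is, C-acylation of a β-diketone by an ester. Ring A closes in the 6-(enolendo)-exo-trig mode with formation of the C4a–C8a bond, and no stereocentre is formed. The step needs Claisen instead of aldol folding and must spare the enone. The first is secured because the ester α-carbon is tied up as the enol ether CH and cannot act as a nucleophile, so acylation is the only six-membered carbocyclisation open to 10. The second is secured because the enone is part of a chelated magnesium diketonate of low electrophilicity and any methoxide addition to it is reversible. Closure of some 11 to flavanone 12 on work-up does no harm, since step 5 makes the same racemic compound.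

Step 5
Reactants: 11 (E)-1-(2,6-dihydroxy-4-methoxyphenyl)-3-(4-methoxyphenyl)prop-2-en-1-one
Product: 12 rac-5-hydroxy-7-methoxy-2-(4-methoxyphenyl)chroman-4-one
Conditions: NaOAc, EtOH, reflux
Reagents that add atoms: none
Why: Base-mediated 6-endo-trig oxa-Michael addition of a phenol to the enone (chalcone–flavanone isomerisation); the two phenols of 11 are equivalent, so only one flavanone can form, and the hydrogen bond of the remaining 5-hydroxyl to the C4 carbonyl holds the equilibrium on the closed side. C2 is formed as the racemate on purpose; its configuration is selected in step 7.

Step 6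
Reactants: 12 rac-5-hydroxy-7-methoxy-2-(4-methoxyphenyl)chroman-4-one; 13 3-methylbut-2-en-1-ol
Product: 14 rac-7-methoxy-2-(4-methoxyphenyl)-5-[(3-methylbut-2-en-1-yl)oxy]chroman-4-one
Conditions: PPh3, DIAD, THF, 0 °C to rt
Reagents that add atoms: none
Why: Mitsunobu etherification: the chelated phenol, the only hydroxyl of 12, is acidic enough to protonate the PPh3–DIAD betaine and is alkylated at the primary carbon of the activated alcohol 13. The neutral medium keeps ring C closed, which an alkylation with carbonate and a prenyl halide would not.

Step 7
Reactants: 14 rac-7-methoxy-2-(4-methoxyphenyl)-5-[(3-methylbut-2-en-1-yl)oxy]chroman-4-one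
Product: 15 (2S)-7-methoxy-2-(4-methoxyphenyl)-5-[(3-methylbut-2-en-1-yl)oxy]chroman-4-one
Conditions: [Cp*RhCl((R,R)-TsDPEN)] (1 mol %), HCO2H/Et3N (5:2), EtOAc, rt, stopped near half conversion
Reagents that add atoms: none
Why: Kinetic resolution by asymmetric transfer hydrogenation, a reaction established for racemic flavanones with this catalyst class: the (R,R)-configured hydride of trivalent rhodium should reduce the (2R)-ketone fast, delivering hydride to C4 on the face of the C2 hydrogen to give the (2R,4R)-cis-flavan-4-ol, while the mismatched (2S)-ketone is recovered and separated by chromatography. The (2S) configuration of 15 is thus selected by the catalyst; the prenyl alkene and the aryl ether are inert to outer-sphere hydride transfer, and the formate buffer is not basic enough to open ring C.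

Step 8
Reactants: 15 (2S)-7-methoxy-2-(4-methoxyphenyl)-5-[(3-methylbut-2-en-1-yl)oxy]chroman-4-one
Product: 18 flowerine, (2S)-5-hydroxy-7-methoxy-2-(4-methoxyphenyl)-8-(3-methylbut-2-en-1-yl)chroman-4-one, via ortho-dienone 16 (not isolated), via para-dienone 17 (not isolated)
Conditions: Eu(fod)3 (10 mol %), acid-free CHCl3, 60 °C, sealed tube
Reagents that add atoms: none
Why: Para-Claisen rearrangement (Claisen then Cope shift) catalysed by the oxophilic Lewis acid Eu(fod)3 (trivalent europium), which binds between the C4 carbonyl and O5: the first [3,3] shift can only go to C6 because C4a is blocked and gives dienone 16, whose 1,5-diene undergoes a Cope shift to C8, and enolisation of 17 gives the chelated phenol. The same cascade is known for 5-O-prenyl flavanones and flavones; C2 takes no part and the neutral conditions should leave its configuration intact.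

## Compound list

1 | 4-hydroxy-6-methyl-2H-pyran-2-one (triacetic acid lactone) | CC1=CC(O)=CC(=O)O1 | starting material
2 | dimethyl sulfate | COS(=O)(=O)OC | starting material
3 | 4-methoxy-6-methyl-2H-pyran-2-one | COC1=CC(=O)OC(C)=C1 | intermediate
4 | (E)-3-(4-methoxyphenyl)prop-2-enoic acid (4-methoxycinnamic acid) | COc1ccc(/C=C/C(=O)O)cc1 | starting material
5 | (E)-1-(1H-imidazol-1-yl)-3-(4-methoxyphenyl)prop-2-en-1-one | COc1ccc(/C=C/C(=O)n2ccnc2)cc1 | intermediate (not isolated)
6 | (E)-N-methoxy-3-(4-methoxyphenyl)-N-methylprop-2-enamide | COc1ccc(/C=C/C(=O)N(C)OC)cc1 | intermediate
7 | 6-(lithiomethyl)-4-methoxy-2H-pyran-2-one | [Li]CC1=CC(OC)=CC(=O)O1 | intermediate (not isolated)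
8 | lithium alkoxide of the N,O-hemiaminal from addition of 7 to the amide carbonyl of 6 | COC1=CC(=O)OC(CC(O[Li])(/C=C/c2ccc(OC)cc2)N(C)OC)=C1 | intermediate (not isolated)
9 | 4-methoxy-6-[(E)-4-(4-methoxyphenyl)-2-oxobut-3-en-1-yl]-2H-pyran-2-one | COC1=CC(=O)OC(CC(=O)/C=C/c2ccc(OC)cc2)=C1 | intermediate
10 | methyl (2E,8E)-3-methoxy-9-(4-methoxyphenyl)-5,7-dioxonona-2,8-dienoate (present as its magnesium enolate, drawn neutral) | COC(=O)/C=C(/OC)CC(=O)CC(=O)/C=C/c1ccc(OC)cc1 | intermediate (not isolated)
11 | (E)-1-(2,6-dihydroxy-4-methoxyphenyl)-3-(4-methoxyphenyl)prop-2-en-1-one | COc1ccc(/C=C/C(=O)c2c(O)cc(OC)cc2O)cc1 | intermediate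
12 | rac-5-hydroxy-7-methoxy-2-(4-methoxyphenyl)chroman-4-one | COc1ccc(C2CC(=O)c3c(O)cc(OC)cc3O2)cc1 | intermediate
13 | 3-methylbut-2-en-1-ol | CC(C)=CCO | starting material
14 | rac-7-methoxy-2-(4-methoxyphenyl)-5-[(3-methylbut-2-en-1-yl)oxy]chroman-4-one | COc1ccc(C2CC(=O)c3c(OCC=C(C)C)cc(OC)cc3O2)cc1 | intermediate
15 | (2S)-7-methoxy-2-(4-methoxyphenyl)-5-[(3-methylbut-2-en-1-yl)oxy]chroman-4-one | COc1ccc([C@@H]2CC(=O)c3c(OCC=C(C)C)cc(OC)cc3O2)cc1 | intermediate
16 | (2S)-7-methoxy-2-(4-methoxyphenyl)-6-(2-methylbut-3-en-2-yl)-2,3-dihydro-4H-chromene-4,5(6H)-dione (C6 unassigned) | COc1ccc([C@@H]2CC(=O)C3=C(O2)C=C(OC)C(C(C)(C)C=C)C3=O)cc1 | intermediate (not isolated)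
17 | (2S)-7-methoxy-2-(4-methoxyphenyl)-8-(3-methylbut-2-en-1-yl)-2,3-dihydro-4H-chromene-4,5(8H)-dione (C8 unassigned) | COc1ccc([C@@H]2CC(=O)C3=C(O2)C(CC=C(C)C)C(OC)=CC3=O)cc1 | intermediate (not isolated)
18 | flowerine, (2S)-5-hydroxy-7-methoxy-2-(4-methoxyphenyl)-8-(3-methylbut-2-en-1-yl)chroman-4-one | COc1ccc([C@@H]2CC(=O)c3c(O)cc(OC)c(CC=C(C)C)c3O2)cc1 | target

## Step count and least certain steps

Total step count: 8. Longest linear sequence: 7 (steps 1, 3, 4, 5, 6, 7, 8 from compound 1; steps 2 to 8 from compound 4 are equally long).

**Step 4 (key step).** The open-chain enolate may be diverted before C-acylation. Possible diversions are conjugate addition of methoxide or of an enolate oxygen to the cinnamoyl unit, return to the lactone, or O-cyclisation to a 4-pyranone; prolonged heating with base may also degrade the enone. The fallback keeps the C4a–C8a Claisen folding but removes the enone from it. It sets out from 3: lithiation as in step 3 and acylation with N-methoxy-N-methylacetamide would give 4-methoxy-6-(2-oxopropyl)-2H-pyran-2-one F1. The same Mg(OMe)2 treatment should fold this to 1-(2,6-dihydroxy-4-methoxyphenyl)ethan-1-one F2. A Claisen–Schmidt condensation of F2 with 4-methoxybenzaldehyde (KOH, EtOH) comes back to the route at 11.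

**Step 3.** Proton transfer from product to the dienolate, early collapse of the tetrahedral adduct, or conjugate addition to the unsaturated amide would lower the yield. The fallback sets out from 3: aldol addition of the lithiated pyrone to (E)-4-methoxycinnamaldehyde would give rac-6-[(E)-2-hydroxy-4-(4-methoxyphenyl)but-3-en-1-yl]-4-methoxy-2H-pyran-2-one F3. Oxidation of the allylic alcohol with Dess–Martin periodinane (NaHCO3, CH2Cl2) returns to the route at 9.

**Step 6.** Etherification of the chelated phenol may be slow, and attack at the tertiary allyl terminus or ring opening by the basic betaine may compete. The fallback moves the prenylation to the chalcone and sets out from 11. One equivalent of prenyl bromide with K2CO3 in acetone should give (E)-1-{2-hydroxy-4-methoxy-6-[(3-methylbut-2-en-1-yl)oxy]phenyl}-3-(4-methoxyphenyl)prop-2-en-1-one F4, since after the first alkylation the remaining phenol is strongly chelated. Closure of its only free phenol (NaOAc, EtOH, reflux) returns to the route at 14.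

**Step 7.** The peri alkoxy group may slow the reduction and lower the discrimination between enantiomers. The sense of selection is predicted by analogy with the parent flavanones and by the usual model for this catalyst family, and it might be reversed, in which case the (S,S)-catalyst would be used. The fallback replaces catalysis by physical resolution: racemic 14 is separated by preparative chromatography on a cellulose tris(3,5-dimethylphenylcarbamate) phase, returning to the route at 15. It makes no compound outside the list (entry F0).

**Step 8.** The configuration at C2 may erode through Lewis-acid-assisted opening of ring C once the free 5-hydroxyl is formed. Dienone 16 may also enolise before the Cope shift, which would leave the allyl unit at C6. The fallback inverts the order of resolution and rearrangement and sets out from 14. The rearrangement is run on the racemate, where more forcing conditions are admissible, to give rac-5-hydroxy-7-methoxy-2-(4-methoxyphenyl)-8-(3-methylbut-2-en-1-yl)chroman-4-one F5. Acetylation (Ac2O, pyridine) would give rac-7-methoxy-2-(4-methoxyphenyl)-8-(3-methylbut-2-en-1-yl)-4-oxochroman-5-yl acetate F6, whose ketone is no longer chelated. The transfer-hydrogenation resolution of step 7 would then leave (2S)-7-methoxy-2-(4-methoxyphenyl)-8-(3-methylbut-2-en-1-yl)-4-oxochroman-5-yl acetate F7. Neutral deacetylation (NH4OAc, aqueous MeOH, rt) returns to the route at 18.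

## Further compounds

F1 | step 4 | 4-methoxy-6-(2-oxopropyl)-2H-pyran-2-one | COC1=CC(=O)OC(CC(C)=O)=C1
F2 | step 4 | 1-(2,6-dihydroxy-4-methoxyphenyl)ethan-1-one | CC(=O)c1c(O)cc(OC)cc1O
F3 | step 3 | rac-6-[(E)-2-hydroxy-4-(4-methoxyphenyl)but-3-en-1-yl]-4-methoxy-2H-pyran-2-one | COC1=CC(=O)OC(CC(O)/C=C/c2ccc(OC)cc2)=C1
F4 | step 6 | (E)-1-{2-hydroxy-4-methoxy-6-[(3-methylbut-2-en-1-yl)oxy]phenyl}-3-(4-methoxyphenyl)prop-2-en-1-one | COc1ccc(/C=C/C(=O)c2c(O)cc(OC)cc2OCC=C(C)C)cc1
F0 | step 7 | none | none
F5 | step 8 | rac-5-hydroxy-7-methoxy-2-(4-methoxyphenyl)-8-(3-methylbut-2-en-1-yl)chroman-4-one | COc1ccc(C2CC(=O)c3c(O)cc(OC)c(CC=C(C)C)c3O2)cc1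
F6 | step 8 | rac-7-methoxy-2-(4-methoxyphenyl)-8-(3-methylbut-2-en-1-yl)-4-oxochroman-5-yl acetate | COc1ccc(C2CC(=O)c3c(OC(C)=O)cc(OC)c(CC=C(C)C)c3O2)cc1
F7 | step 8 | (2S)-7-methoxy-2-(4-methoxyphenyl)-8-(3-methylbut-2-en-1-yl)-4-oxochroman-5-yl acetate | COc1ccc([C@@H]2CC(=O)c3c(OC(C)=O)cc(OC)c(CC=C(C)C)c3O2)cc1
A1 | alternative 1 | (S)-7-methoxy-5-(methoxymethoxy)-2-(4-methoxyphenyl)-8-(3-methylbut-2-en-1-yl)chroman-4-one | COc1ccc([C@@H]2CC(=O)c3c(OCOC)cc(OC)c(CC=C(C)C)c3O2)cc1
A2 | alternative 1 | methyl (S)-3-hydroxy-3-(4-methoxyphenyl)propanoate | COC(=O)C[C@H](O)c1ccc(OC)cc1
A3 | alternative 1 | 3-methoxy-5-(methoxymethoxy)-2-(3-methylbut-2-en-1-yl)-6-(trimethylsilyl)phenyl trifluoromethanesulfonate | COCOc1cc(OC)c(CC=C(C)C)c(OS(=O)(=O)C(F)(F)F)c1[Si](C)(C)C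
A4 | alternative 2 | (S)-4,5-bis(tert-butyldimethylsilyloxy)-7-methoxy-2-(4-methoxyphenyl)-2H-chromene | COc1ccc([C@@H]2C=C(O[Si](C)(C)C(C)(C)C)c3c(O[Si](C)(C)C(C)(C)C)cc(OC)cc3O2)cc1
A5 | alternative 2 | (S)-tert-butyl{[1-(2-{[tert-butyl(dimethyl)silyl]oxy}-4-methoxy-6-{[1-(4-methoxyphenyl)prop-2-en-1-yl]oxy}phenyl)ethenyl]oxy}dimethylsilane | C=C(O[Si](C)(C)C(C)(C)C)c1c(O[Si](C)(C)C(C)(C)C)cc(OC)cc1O[C@@H](C=C)c1ccc(OC)cc1
A6 | alternative 3 | (S)-5,7-dimethoxy-2-(4-methoxyphenyl)-8-(3-methylbut-2-en-1-yl)chroman-4-one | COc1ccc([C@@H]2CC(=O)c3c(OC)cc(OC)c(CC=C(C)C)c3O2)cc1
A7 | alternative 3 | 2-diazo-1-{4,6-dimethoxy-2-[(4-methoxybenzyl)oxy]-3-(3-methylbut-2-en-1-yl)phenyl}ethan-1-one | COc1ccc(COc2c(CC=C(C)C)c(OC)cc(OC)c2C(=O)C=[N+]=[N-])cc1
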